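**Retrosynthetic overview**
- Ring labels: ring A is the benzo ring of the chroman, ring B the pendant aryl ring, ring C the pyran ring. The 1,1-dimethylallyl group at C5' is made last, by aromatic Claisen rearrangement of the O4' prenyl ether; C5' is the only free ortho position.
- The 4'-O-prenyl isoflavan is cut into resorcinol and a 2-arylpropanedial by an asymmetric reductive [3+3] annulation that makes O1–C2 and C4–C4a, closes ring C and sets C3.
- Enabling feature: O1 and C4a are neighbouring atoms of a resorcinol ring A, with C4a para to the C7 hydroxyl. C2 and C4 are two unsubstituted CH2 groups flanking the only stereocentre C3, so ring C is the doubly reduced condensation product of a symmetric C,O-dinucleophile and a symmetric 2-aryl-1,3-dialdehyde.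
- The arylpropanedial comes from 2,3,4-trihydroxybenzaldehyde (ring B) by ketal-directed 2-O-methylation, aldehyde-directed 4-O-prenylation, Wittig homologation and Vilsmeier formylation.
- Ring order: rings A and B are bought as benzenes; ring C is the only ring formed, in step 7.

Key step: step 7

Assumption: the sense of induction of the chiral acid in step 7 cannot be predicted with certainty; the enantiomer used is the one with which the protonation at C3 favours the (3S)-chroman.

**Step 1**
Reactants: 1 2,3,4-trihydroxybenzaldehyde; 2 dichlorodiphenylmethane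
Product: 3 4-hydroxy-2,2-diphenyl-1,3-benzodioxole-5-carbaldehyde
Conditions: Ph2O, 175 °C
Reagents that add atoms: dichlorodiphenylmethane ClC(Cl)(c1ccccc1)c1ccccc1
Why: Catechol ketalisation with a gem-dichloride; the 2-hydroxyl is held in a hydrogen bond to the aldehyde, so the 3,4-diol pair should be bridged and the 2-OH left free.

**Step 2**
Reactants: 3 4-hydroxy-2,2-diphenyl-1,3-benzodioxole-5-carbaldehyde; 4 iodomethane
Product: 5 4-methoxy-2,2-diphenyl-1,3-benzodioxole-5-carbaldehyde
Conditions: K2CO3, DMF, 40 °C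
Reagents that add atoms: iodomethane CI
Why: Williamson O-methylation of the only free phenol.

**Step 3**
Reactants: 5 4-methoxy-2,2-diphenyl-1,3-benzodioxole-5-carbaldehyde
Product: 6 3,4-dihydroxy-2-methoxybenzaldehyde
Conditions: AcOH/H2O 4:1, reflux
Reagents that add atoms: none
Why: Acid hydrolysis of the diphenylmethylene ketal, which should leave the methyl ether and the aldehyde untouched.

**Step 4**
Reactants: 6 3,4-dihydroxy-2-methoxybenzaldehyde; 7 1-bromo-3-methylbut-2-ene (prenyl bromide)
Product: 8 3-hydroxy-2-methoxy-4-[(3-methylbut-2-en-1-yl)oxy]benzaldehyde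
Conditions: NaHCO3, NaI (cat.), DMF, 40 °C
Reagents that add atoms: 1-bromo-3-methylbut-2-ene CC(C)=CCBr
Why: Regioselective Williamson etherification; the 4-OH is para to the aldehyde and much the more acidic, so hydrogen carbonate should ionise only this phenol, while the 3-OH is meta and flanked on both sides.

**Step 5**
Reactants: 8 3-hydroxy-2-methoxy-4-[(3-methylbut-2-en-1-yl)oxy]benzaldehyde; 9 (methoxymethyl)triphenylphosphonium chloride
Product: 10 2-methoxy-3-(2-methoxyethenyl)-6-[(3-methylbut-2-en-1-yl)oxy]phenol (E/Z mixture)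
Conditions: KOtBu (2.6 equiv), 9 (2.5 equiv), THF, 0 °C to rt; aq. NH4Cl
Reagents that add atoms: (methoxymethyl)triphenylphosphonium chloride COC[P+](c1ccccc1)(c1ccccc1)c1ccccc1.[Cl-]
Why: Wittig methoxymethylenation; the extra base covers the phenol, whose phenoxide is meta to the aldehyde and does not deactivate it.

**Step 6**
Reactants: 10 2-methoxy-3-(2-methoxyethenyl)-6-[(3-methylbut-2-en-1-yl)oxy]phenol; 11 (chloromethylene)dimethyliminium chloride
Product: 13 2-{3-hydroxy-2-methoxy-4-[(3-methylbut-2-en-1-yl)oxy]phenyl}propanedial (present largely as its enol), via methoxypropeniminium chloride 12 (not isolated)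
Conditions: 11 (2.5 equiv), 2,6-lutidine, CH2Cl2, 0 °C to rt; then 2 M NaOH, 60 °C; then 1 M HCl to pH 4, 0 °C
Reagents that add atoms: (chloromethylene)dimethyliminium chloride C[N+](C)=CCl.[Cl-]; sodium hydroxide (aqueous) [Na+].[OH-]
Why: Vilsmeier–Haack formylation of the enol ether at its nucleophilic aryl-bearing carbon, followed by alkaline hydrolysis of the iminium and enol ether ends to the 2-arylmalondialdehyde; any aryl formate formed at the phenol should be cleaved in the same hydrolysis.

**Step 7**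
Reactants: 13 2-{3-hydroxy-2-methoxy-4-[(3-methylbut-2-en-1-yl)oxy]phenyl}propanedial; 14 benzene-1,3-diol (resorcinol)
Product: 17 (3S)-3-{3-hydroxy-2-methoxy-4-[(3-methylbut-2-en-1-yl)oxy]phenyl}-3,4-dihydro-2H-chromen-7-ol, via chromenylium ion pair 15 (not isolated), via 4H-chromene 16 (not isolated)
Conditions: 3,3'-bis(2,4,6-triisopropylphenyl)-1,1'-binaphthyl-2,2'-diyl hydrogen phosphate (10 mol %; the enantiomer that delivers the (3S) product), diethyl 2,6-dimethyl-1,4-dihydropyridine-3,5-dicarboxylate (Hantzsch ester, 2.4 equiv), 14 (1.3 equiv), 5 Å molecular sieves, CHCl3, 45 °C, argon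
Reagents that add atoms: benzene-1,3-diol Oc1cccc(O)c1
Why: Proposed new method: the phosphoric acid is expected to catalyse first the [3+3] condensation (Friedel–Crafts attack of a resorcinol carbon on one protonated formyl group of 13, loss of water, 6-exo-trig addition of the neighbouring phenol oxygen to the other formyl carbon, loss of water), which closes ring C and forms C4–C4a and O1–C2 in the chromenylium phosphate 15; the dihydropyridine then gives hydride to C4 (16), the chiral acid protonates C3 of the C2=C3 enol ether inside the ion pair, and a second hydride goes to C2. The closest known reaction types are the strong-acid condensation of resorcinols with arylmalondialdehydes to isoflavylium salts and the chiral phosphoric acid catalysed transfer hydrogenation of 3-substituted quinolines, which runs through the same order of 1,4-hydride addition, enantioselective protonation and 1,2-hydride addition; continuous reduction of the cation is what should let a catalytic amount of a weaker acid drive the condensation. The only new stereocentre, C3, is under catalyst control in the protonation step (or in the hydride capture, if protonation is reversible), and the bulky 3,3'-aryl groups of the acid are relied on to tell the faces of the planar enol ether apart. Regioselectivity on ring A is secured by the symmetry of resorcinol, whose two reactive carbons are equivalent (each ortho to one hydroxyl and para to the other) while the carbon between the hydroxyls is hindered, and the symmetry of the dialdehyde makes C2 and C4 interchangeable. Chemoselectivity rests on the dihydropyridine reducing only cationic intermediates, so the prenyl ether, the free phenols and unreacted aldehyde should be left alone.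

**Step 8**
Reactants: 17 (3S)-3-{3-hydroxy-2-methoxy-4-[(3-methylbut-2-en-1-yl)oxy]phenyl}-3,4-dihydro-2H-chromen-7-ol
Product: 19 (3S)-3-[3,4-dihydroxy-2-methoxy-5-(2-methylbut-3-en-2-yl)phenyl]-3,4-dihydro-2H-chromen-7-ol, via cyclohexadienone 18 (not isolated)
Conditions: N,N-diethylaniline, 190 °C, sealed tube, argon
Reagents that add atoms: none
Why: Aromatic Claisen rearrangement ([3,3]-sigmatropic) should deliver the dimethyl-substituted allyl terminus to C5', the only free ortho position (C3' carries the hydroxyl, the para position is substituted), and the dienone tautomerises to the phenol; C3 is remote and not enolisable, so its configuration is kept.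

**Compound list**
1 | 2,3,4-trihydroxybenzaldehyde | O=Cc1ccc(O)c(O)c1O | starting material
2 | dichlorodiphenylmethane | ClC(Cl)(c1ccccc1)c1ccccc1 | starting material
3 | 4-hydroxy-2,2-diphenyl-1,3-benzodioxole-5-carbaldehyde | O=Cc1ccc2OC(c3ccccc3)(c3ccccc3)Oc2c1O | intermediate
4 | iodomethane | CI | starting material
5 | 4-methoxy-2,2-diphenyl-1,3-benzodioxole-5-carbaldehyde | O=Cc1ccc2OC(c3ccccc3)(c3ccccc3)Oc2c1OC | intermediate
6 | 3,4-dihydroxy-2-methoxybenzaldehyde | O=Cc1ccc(O)c(O)c1OC | intermediate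
7 | 1-bromo-3-methylbut-2-ene | CC(C)=CCBr | starting material
8 | 3-hydroxy-2-methoxy-4-[(3-methylbut-2-en-1-yl)oxy]benzaldehyde | O=Cc1ccc(OCC=C(C)C)c(O)c1OC | intermediate
9 | (methoxymethyl)triphenylphosphonium chloride | COC[P+](c1ccccc1)(c1ccccc1)c1ccccc1.[Cl-] | starting material
10 | 2-methoxy-3-(2-methoxyethenyl)-6-[(3-methylbut-2-en-1-yl)oxy]phenol (E/Z mixture) | COC=Cc1ccc(OCC=C(C)C)c(O)c1OC | intermediate
11 | (chloromethylene)dimethyliminium chloride | C[N+](C)=CCl.[Cl-] | starting material
12 | (2-{3-hydroxy-2-methoxy-4-[(3-methylbut-2-en-1-yl)oxy]phenyl}-3-methoxyprop-2-en-1-ylidene)dimethylammonium chloride | COC=C(C=[N+](C)C)c1ccc(OCC=C(C)C)c(O)c1OC.[Cl-] | intermediate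
13 | 2-{3-hydroxy-2-methoxy-4-[(3-methylbut-2-en-1-yl)oxy]phenyl}propanedial | O=CC(C=O)c1ccc(OCC=C(C)C)c(O)c1OC | intermediate
14 | benzene-1,3-diol (resorcinol) | Oc1cccc(O)c1 | starting material
15 | 7-hydroxy-3-{3-hydroxy-2-methoxy-4-[(3-methylbut-2-en-1-yl)oxy]phenyl}chromenylium (cation shown; counter-ion is the phosphate of the catalyst) | Oc1ccc2cc(-c3ccc(OCC=C(C)C)c(O)c3OC)c[o+]c2c1 | intermediate
16 | 3-{3-hydroxy-2-methoxy-4-[(3-methylbut-2-en-1-yl)oxy]phenyl}-4H-chromen-7-ol | Oc1ccc2CC(=COc2c1)c1ccc(OCC=C(C)C)c(O)c1OC | intermediate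
17 | (3S)-3-{3-hydroxy-2-methoxy-4-[(3-methylbut-2-en-1-yl)oxy]phenyl}-3,4-dihydro-2H-chromen-7-ol | CC(C)=CCOc1ccc([C@H]2COc3cc(O)ccc3C2)c(OC)c1O | intermediate
18 | 2-hydroxy-4-[(3S)-7-hydroxy-3,4-dihydro-2H-chromen-3-yl]-3-methoxy-6-(2-methylbut-3-en-2-yl)cyclohexa-2,4-dien-1-one | C=CC(C)(C)C1C=C([C@H]2COc3cc(O)ccc3C2)C(OC)=C(O)C1=O | intermediate
19 | (3S)-3-[3,4-dihydroxy-2-methoxy-5-(2-methylbut-3-en-2-yl)phenyl]-3,4-dihydro-2H-chromen-7-ol | C=CC(C)(C)c1cc([C@H]2COc3cc(O)ccc3C2)c(OC)c(O)c1O | target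

**Step count**
Total steps: 8. Longest linear sequence: 8 steps (1 to 19).

**Steps most likely to fail**

**Step 7 (proposed new method).** The weak chiral acid may not carry the condensation through to the chromenylium stage, the product phenol may be attacked again by cationic intermediates, or the protonation at C3 may show poor facial selectivity. The fallback uses known chemistry and builds ring C by auxiliary-controlled alkylation and Mitsunobu etherification instead of annulation. It sets out from 10 and comes back to the route at 17.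
- Silylation of 10 (tert-butyldimethylsilyl chloride, imidazole, DMF) should give tert-butyl{2-methoxy-3-(2-methoxyethenyl)-6-[(3-methylbut-2-en-1-yl)oxy]phenoxy}dimethylsilane F1.
- Hydrolysis of the enol ether (2 M HCl, THF, rt) should give 2-{3-[(tert-butyldimethylsilyl)oxy]-2-methoxy-4-[(3-methylbut-2-en-1-yl)oxy]phenyl}acetaldehyde F2.
- Pinnick oxidation (NaClO2, NaH2PO4, large excess of 2-methylbut-2-ene, t-BuOH/H2O) should give {3-[(tert-butyldimethylsilyl)oxy]-2-methoxy-4-[(3-methylbut-2-en-1-yl)oxy]phenyl}acetic acid F3.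
- Activation with pivaloyl chloride/Et3N and reaction with lithiated (4S)-4-benzyl-1,3-oxazolidin-2-one (n-BuLi, THF, −78 °C) should give (4S)-4-benzyl-3-({3-[(tert-butyldimethylsilyl)oxy]-2-methoxy-4-[(3-methylbut-2-en-1-yl)oxy]phenyl}acetyl)-1,3-oxazolidin-2-one F4.
- In parallel, commercial 2,4-dihydroxybenzaldehyde is silylated (tert-butyldimethylsilyl chloride, imidazole) to 2,4-bis[(tert-butyldimethylsilyl)oxy]benzaldehyde F5, reduced (NaBH4, MeOH, 0 °C) to {2,4-bis[(tert-butyldimethylsilyl)oxy]phenyl}methanol F6, and brominated (CBr4, PPh3, CH2Cl2, 0 °C) to {[4-(bromomethyl)-1,3-phenylene]bis(oxy)}bis(tert-butyldimethylsilane) F7, which is used at once.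
- Evans alkylation of the sodium enolate of F4 (NaN(SiMe3)2, THF, −78 °C) with F7 should give (4S)-4-benzyl-3-[(2S)-3-{2,4-bis[(tert-butyldimethylsilyl)oxy]phenyl}-2-{3-[(tert-butyldimethylsilyl)oxy]-2-methoxy-4-[(3-methylbut-2-en-1-yl)oxy]phenyl}propanoyl]-1,3-oxazolidin-2-one F8. The bromide enters the chelated Z-enolate on the face away from the benzyl group of the auxiliary.
- Reductive removal of the auxiliary (LiBH4, THF/MeOH, 0 °C) should give (2S)-3-{2,4-bis[(tert-butyldimethylsilyl)oxy]phenyl}-2-{3-[(tert-butyldimethylsilyl)oxy]-2-methoxy-4-[(3-methylbut-2-en-1-yl)oxy]phenyl}propan-1-ol F9.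
- Desilylation (Bu4NF, THF, 0 °C) should give 4-[(2S)-3-hydroxy-2-{3-hydroxy-2-methoxy-4-[(3-methylbut-2-en-1-yl)oxy]phenyl}propyl]benzene-1,3-diol F10.
- Mitsunobu etherification (PPh3, diisopropyl azodicarboxylate, THF, 0 °C) should close ring C at the only phenol that can reach the carbinol and give 17.

**Step 8.** At 190 °C the allylic C–O bond may ionise (loss of the prenyl group), or the new ortho-allyl phenol may cyclise onto its alkene, on a late and valuable triphenol. The fallback moves the sigmatropic step to the simple aldehyde and carries the finished side chain through the annulation. It sets out from 8 and comes back at 19.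
- Claisen rearrangement of 8 (N,N-diethylaniline, 190 °C) should give 3,4-dihydroxy-2-methoxy-5-(2-methylbut-3-en-2-yl)benzaldehyde F11.
- Protection (NaH, chloromethyl methyl ether, DMF, 0 °C) should give 2-methoxy-3,4-bis(methoxymethoxy)-5-(2-methylbut-3-en-2-yl)benzaldehyde F12.
- Wittig methoxymethylenation as in step 5 should give 2-methoxy-1-(2-methoxyethenyl)-3,4-bis(methoxymethoxy)-5-(2-methylbut-3-en-2-yl)benzene F13.
- Formylation and hydrolysis as in step 6 should give 2-[2-methoxy-3,4-bis(methoxymethoxy)-5-(2-methylbut-3-en-2-yl)phenyl]propanedial F14.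
- Annulation with 14 under the conditions of step 7 should give (3S)-3-[2-methoxy-3,4-bis(methoxymethoxy)-5-(2-methylbut-3-en-2-yl)phenyl]-3,4-dihydro-2H-chromen-7-ol F15.
- Acetal cleavage (HCl, MeOH, rt) should give 19.

**Step 6.** The iminium salt may attack the electron-rich ring or the free phenol instead of the enol ether, and the HCl set free may cleave the prenyl ether. The fallback introduces the second formyl carbon under neutral conditions by condensation of an enolisable aldehyde with an aminal ester. It sets out from 10 and comes back at 13.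
- Mild hydrolysis of 10 (2 M HCl, THF, rt) should give 2-{3-hydroxy-2-methoxy-4-[(3-methylbut-2-en-1-yl)oxy]phenyl}acetaldehyde F16.
- Condensation with tert-butoxybis(dimethylamino)methane (toluene, 80 °C) should give 3-(dimethylamino)-2-{3-hydroxy-2-methoxy-4-[(3-methylbut-2-en-1-yl)oxy]phenyl}prop-2-enal F17.
- Hydrolysis (2 M NaOH, EtOH, 70 °C; then 1 M HCl to pH 4) should give 13.

**Further compounds**
F1 | step 7 | tert-butyl{2-methoxy-3-(2-methoxyethenyl)-6-[(3-methylbut-2-en-1-yl)oxy]phenoxy}dimethylsilane | COC=Cc1ccc(OCC=C(C)C)c(O[Si](C)(C)C(C)(C)C)c1OC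
F2 | step 7 | 2-{3-[(tert-butyldimethylsilyl)oxy]-2-methoxy-4-[(3-methylbut-2-en-1-yl)oxy]phenyl}acetaldehyde | O=CCc1ccc(OCC=C(C)C)c(O[Si](C)(C)C(C)(C)C)c1OC
F3 | step 7 | {3-[(tert-butyldimethylsilyl)oxy]-2-methoxy-4-[(3-methylbut-2-en-1-yl)oxy]phenyl}acetic acid | OC(=O)Cc1ccc(OCC=C(C)C)c(O[Si](C)(C)C(C)(C)C)c1OC
F4 | step 7 | (4S)-4-benzyl-3-({3-[(tert-butyldimethylsilyl)oxy]-2-methoxy-4-[(3-methylbut-2-en-1-yl)oxy]phenyl}acetyl)-1,3-oxazolidin-2-one | O=C(Cc1ccc(OCC=C(C)C)c(O[Si](C)(C)C(C)(C)C)c1OC)N1[C@@H](Cc2ccccc2)COC1=O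
F5 | step 7 | 2,4-bis[(tert-butyldimethylsilyl)oxy]benzaldehyde | O=Cc1ccc(O[Si](C)(C)C(C)(C)C)cc1O[Si](C)(C)C(C)(C)C
F6 | step 7 | {2,4-bis[(tert-butyldimethylsilyl)oxy]phenyl}methanol | OCc1ccc(O[Si](C)(C)C(C)(C)C)cc1O[Si](C)(C)C(C)(C)C
F7 | step 7 | {[4-(bromomethyl)-1,3-phenylene]bis(oxy)}bis(tert-butyldimethylsilane) | BrCc1ccc(O[Si](C)(C)C(C)(C)C)cc1O[Si](C)(C)C(C)(C)C
F8 | step 7 | (4S)-4-benzyl-3-[(2S)-3-{2,4-bis[(tert-butyldimethylsilyl)oxy]phenyl}-2-{3-[(tert-butyldimethylsilyl)oxy]-2-methoxy-4-[(3-methylbut-2-en-1-yl)oxy]phenyl}propanoyl]-1,3-oxazolidin-2-one | O=C([C@@H](Cc1ccc(O[Si](C)(C)C(C)(C)C)cc1O[Si](C)(C)C(C)(C)C)c1ccc(OCC=C(C)C)c(O[Si](C)(C)C(C)(C)C)c1OC)N1[C@@H](Cc2ccccc2)COC1=O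
F9 | step 7 | (2S)-3-{2,4-bis[(tert-butyldimethylsilyl)oxy]phenyl}-2-{3-[(tert-butyldimethylsilyl)oxy]-2-methoxy-4-[(3-methylbut-2-en-1-yl)oxy]phenyl}propan-1-ol | OC[C@@H](Cc1ccc(O[Si](C)(C)C(C)(C)C)cc1O[Si](C)(C)C(C)(C)C)c1ccc(OCC=C(C)C)c(O[Si](C)(C)C(C)(C)C)c1OC
F10 | step 7 | 4-[(2S)-3-hydroxy-2-{3-hydroxy-2-methoxy-4-[(3-methylbut-2-en-1-yl)oxy]phenyl}propyl]benzene-1,3-diol | OC[C@@H](Cc1ccc(O)cc1O)c1ccc(OCC=C(C)C)c(O)c1OC
F11 | step 8 | 3,4-dihydroxy-2-methoxy-5-(2-methylbut-3-en-2-yl)benzaldehyde | O=Cc1cc(C(C)(C)C=C)c(O)c(O)c1OC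
F12 | step 8 | 2-methoxy-3,4-bis(methoxymethoxy)-5-(2-methylbut-3-en-2-yl)benzaldehyde | O=Cc1cc(C(C)(C)C=C)c(OCOC)c(OCOC)c1OC
F13 | step 8 | 2-methoxy-1-(2-methoxyethenyl)-3,4-bis(methoxymethoxy)-5-(2-methylbut-3-en-2-yl)benzene | COC=Cc1cc(C(C)(C)C=C)c(OCOC)c(OCOC)c1OC
F14 | step 8 | 2-[2-methoxy-3,4-bis(methoxymethoxy)-5-(2-methylbut-3-en-2-yl)phenyl]propanedial | O=CC(C=O)c1cc(C(C)(C)C=C)c(OCOC)c(OCOC)c1OC
F15 | step 8 | (3S)-3-[2-methoxy-3,4-bis(methoxymethoxy)-5-(2-methylbut-3-en-2-yl)phenyl]-3,4-dihydro-2H-chromen-7-ol | C=CC(C)(C)c1cc([C@H]2COc3cc(O)ccc3C2)c(OC)c(OCOC)c1OCOC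
F16 | step 6 | 2-{3-hydroxy-2-methoxy-4-[(3-methylbut-2-en-1-yl)oxy]phenyl}acetaldehyde | O=CCc1ccc(OCC=C(C)C)c(O)c1OC
F17 | step 6 | 3-(dimethylamino)-2-{3-hydroxy-2-methoxy-4-[(3-methylbut-2-en-1-yl)oxy]phenyl}prop-2-enal | CN(C)C=C(C=O)c1ccc(OCC=C(C)C)c(O)c1OC
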